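**Retrosynthetic overview**

1. The target is read as ring A–CH2–ring B–CH2–ring C: a central butyrylphloroglucinol (ring B) flanked by two identical butyrylfilicinic acid rings (A and C). Their ring atoms are numbered C1 = ring C=O next to the bridge-bearing carbon, C2 = butanoyl-bearing carbon, C3, C4 = C(CH3)2, C5, C6 = bridge-bearing carbon.
2. One retrosynthetic operation cuts four bonds: C1–C6 in ring A and in ring C (Dieckmann/Claisen closure) and both ring B–CH2 bonds (arene C-Michael addition). This leads to aryl ketone 4 and two molecules of the acyclic triketo ester vinyl ketone 13, stored as its β-sulfonyl ketone 12.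
3. Enabling feature: in rings A and C, C6 is α to the C5 carbonyl whose other α-carbon is the quaternary C4, so this ketone can enolize only toward C6. The bridge CH2 is β to C5 (an enone terminus), the acyl carbon C1 closes a six-membered ring with C6, and ring B is a phloroglucinol with two equivalent free nucleophilic carbons, so the twofold symmetry lets one operation build both halves.
4. 12 comes from methyl isobutyrylacetate 5 (γ-dianion aldol with 3-(methylsulfanyl)propanal, oxidation, C-butyrylation, S-oxidation); 4 comes from phloroglucinol by Hoesch acylation.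
5. Ring order: ring B is bought as phloroglucinol; rings A and C are formed last, together, in the key step.

Key step: step 6

Remark: the target has no stereocentre; the β-tricarbonyl compounds 11–15 are mixtures of enol tautomers and each is drawn in one form (the acyclic ones as the triketo form).

**Route**

Step 1
Reactants: 1 phloroglucinol, 2 butyronitrile
Product: 4 1-(2,4,6-trihydroxyphenyl)butan-1-one, via ketiminium chloride 3 (not isolated)
Conditions: HCl (g), ZnCl2 (cat.), Et2O, 0 °C; then H2O, reflux
Reagents that add atoms: butyronitrile 2, CCCC#N; water, O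
Why: Hoesch reaction, in which the nitrile activated by HCl acylates the very electron-rich arene once only, because the ketiminium salt 3 is deactivated toward a second acylation and is hydrolysed to the aryl ketone afterwards.

Step 2
Reactants: 5 methyl 4-methyl-3-oxopentanoate, 6 3-(methylsulfanyl)propanal
Product: 8 methyl 5-hydroxy-4,4-dimethyl-7-(methylsulfanyl)-3-oxoheptanoate (racemic), via dianion 7 (not isolated)
Conditions: NaH, THF, 0 °C; n-BuLi, 0 °C; then 6, −78 °C; aq. HCl quench
Reagents that add atoms: 3-(methylsulfanyl)propanal 6, CSCCC=O
Why: aldol addition of a β-keto ester dianion, whose second deprotonation can occur only at the tertiary γ-carbon and whose γ-carbanion should add to the aldehyde at −78 °C faster than it deprotonates it, building the quaternary C(CH3)2 centre; the carbinol centre forms racemic, which is of no consequence because step 3 removes it.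

Step 3
Reactants: 8 methyl 5-hydroxy-4,4-dimethyl-7-(methylsulfanyl)-3-oxoheptanoate
Product: 9 methyl 4,4-dimethyl-7-(methylsulfanyl)-3,5-dioxoheptanoate
Conditions: Dess–Martin periodinane, CH2Cl2, 0 °C → rt
Reagents that add atoms: none
Why: Dess–Martin oxidation of a hindered secondary alcohol under near-neutral conditions should leave the thioether and the β-keto ester untouched, and the quaternary C4 rules out elimination.

Step 4
Reactants: 9 methyl 4,4-dimethyl-7-(methylsulfanyl)-3,5-dioxoheptanoate, 10 butyryl chloride
Product: 11 methyl 2-butanoyl-4,4-dimethyl-7-(methylsulfanyl)-3,5-dioxoheptanoate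
Conditions: MgCl2, pyridine, CH2Cl2, 0 °C → rt; 1 M HCl work-up
Reagents that add atoms: butyryl chloride 10, CCCC(Cl)=O
Why: magnesium-mediated C-acylation of a β-keto ester (soft enolization), in which the chelated magnesium enolate is acylated at carbon at C2, the only doubly activated position, while pyridine is too weak a base to enolize the C5 ketone or to expel the thiolate.

Step 5
Reactants: 11 methyl 2-butanoyl-4,4-dimethyl-7-(methylsulfanyl)-3,5-dioxoheptanoate
Product: 12 methyl 2-butanoyl-7-(methanesulfonyl)-4,4-dimethyl-3,5-dioxoheptanoate
Conditions: mCPBA (2.2 equiv), CH2Cl2, 0 °C → rt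
Reagents that add atoms: mCPBA (3-chloroperoxybenzoic acid), OOC(=O)c1cccc(Cl)c1
Why: peracid oxidation of a sulfide to the sulfone is much faster than Baeyer–Villiger oxidation of the hindered ketones or attack on the hydrogen-bonded, electron-poor tricarbonyl enol, and it turns the inert thioether into a sulfinate leaving group β to the C5 ketone.

Step 6
Reactants: 4 1-(2,4,6-trihydroxyphenyl)butan-1-one, 12 methyl 2-butanoyl-7-(methanesulfonyl)-4,4-dimethyl-3,5-dioxoheptanoate
Product: 15 CNP0287270.0, 2-butanoyl-6-({3-butanoyl-5-[(5-butanoyl-2,4-dihydroxy-3,3-dimethyl-6-oxocyclohexa-1,4-dien-1-yl)methyl]-2,4,6-trihydroxyphenyl}methyl)-3,5-dihydroxy-4,4-dimethylcyclohexa-2,5-dien-1-one, via vinyl ketone 13 (not isolated), via twofold Michael adduct 14 (not isolated)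
Conditions: 4 (1 equiv), 12 (2.1 equiv), t-BuOK (10 equiv), THF/t-BuOH, 0 °C → rt; then cold 1 M HCl
Reagents that add atoms: none
Why: Proposed new method: excess t-BuOK removes first the tricarbonyl C–H of 12 and then the C6–H next to the C5 ketone, whose enolate expels methanesulfinate (E1cB, the standard use of a β-sulfonyl ketone as a vinyl ketone surrogate) to give 13, and the phloroglucinolate of 4 adds through its two free ring carbons to the enone terminus (Friedel–Crafts-type C-Michael addition, known for acylphloroglucinols and vinyl ketones) and rearomatizes to 14. Each C6 enolate of 14, the only enolate the C5 ketone can form because C4 is quaternary, then attacks the C1 ester in a 6-exo-trig Dieckmann (Claisen) closure that makes the C1–C6 bond of ring A and of ring C and ejects methoxide; the closest known reaction types are the Michael–Claisen annulation that gives dimedone and the Claisen cyclization of polyketo esters to acylphloroglucinols, and what is new is their twofold coupling to an arene C-nucleophile in one flask. No stereocentre is formed. The step needs C- over O-alkylation of the phenoxide (soft acceptor, and O-adducts revert by retro-oxa-Michael reaction), Claisen attack at the ester instead of aldol attack at the butanoyl carbonyl (the two ketone oxygens carry the charge of the tricarbonyl anion, the ester is its most electrophilic carbonyl, and only the Claisen path is irreversible, which also returns any O-acylated enol lactone to the C-acylated product), and tolerance of a 6-endo Michael addition of the tricarbonyl anion to its own enone (reversible under stoichiometric base, because the stabilized carbanion is expelled again). The same anionic charge shields the 2,2-dimethyl-1,3-dione against retro-Claisen cleavage, and the outcome should not depend on the order of events, because ring closure before sulfinate loss gives a methylene-trione acceptor that the phloroglucinolate captures to the same product.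

**Compound list**

1 | phloroglucinol (benzene-1,3,5-triol) | Oc1cc(O)cc(O)c1 | starting material
2 | butyronitrile | CCCC#N | starting material
3 | 1-(2,4,6-trihydroxyphenyl)butan-1-iminium chloride | CCCC(=[NH2+])c1c(O)cc(O)cc1O.[Cl-] | intermediate
4 | 1-(2,4,6-trihydroxyphenyl)butan-1-one | CCCC(=O)c1c(O)cc(O)cc1O | intermediate
5 | methyl 4-methyl-3-oxopentanoate (methyl isobutyrylacetate) | COC(=O)CC(=O)C(C)C | starting material
6 | 3-(methylsulfanyl)propanal | CSCCC=O | starting material
7 | sodium lithium dianion (bis-enolate) of 5 | CC(C)=C([O-])C=C([O-])OC.[Na+].[Li+] | intermediate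
8 | methyl 5-hydroxy-4,4-dimethyl-7-(methylsulfanyl)-3-oxoheptanoate (racemic) | COC(=O)CC(=O)C(C)(C)C(O)CCSC | intermediate
9 | methyl 4,4-dimethyl-7-(methylsulfanyl)-3,5-dioxoheptanoate | COC(=O)CC(=O)C(C)(C)C(=O)CCSC | intermediate
10 | butyryl chloride | CCCC(Cl)=O | starting material
11 | methyl 2-butanoyl-4,4-dimethyl-7-(methylsulfanyl)-3,5-dioxoheptanoate | COC(=O)C(C(=O)CCC)C(=O)C(C)(C)C(=O)CCSC | intermediate
12 | methyl 2-butanoyl-7-(methanesulfonyl)-4,4-dimethyl-3,5-dioxoheptanoate | COC(=O)C(C(=O)CCC)C(=O)C(C)(C)C(=O)CCS(C)(=O)=O | intermediate
13 | methyl 2-butanoyl-4,4-dimethyl-3,5-dioxohept-6-enoate (formed as its potassium salt, drawn neutral) | COC(=O)C(C(=O)CCC)C(=O)C(C)(C)C(=O)C=C | intermediate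
14 | dimethyl 7,7'-(5-butanoyl-2,4,6-trihydroxy-1,3-phenylene)bis(2-butanoyl-4,4-dimethyl-3,5-dioxoheptanoate) (formed as its potassium salt, drawn neutral) | CCCC(=O)c1c(O)c(CCC(=O)C(C)(C)C(=O)C(C(=O)CCC)C(=O)OC)c(O)c(CCC(=O)C(C)(C)C(=O)C(C(=O)CCC)C(=O)OC)c1O | intermediate
15 | CNP0287270.0, 2-butanoyl-6-({3-butanoyl-5-[(5-butanoyl-2,4-dihydroxy-3,3-dimethyl-6-oxocyclohexa-1,4-dien-1-yl)methyl]-2,4,6-trihydroxyphenyl}methyl)-3,5-dihydroxy-4,4-dimethylcyclohexa-2,5-dien-1-one | CCCC(=O)C1=C(O)C(C)(C)C(O)=C(Cc2c(O)c(CC3=C(O)C(C)(C)C(O)=C(C(=O)CCC)C3=O)c(O)c(C(=O)CCC)c2O)C1=O | target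

**Step count and risks**

Total step count: 6. Longest linear sequence: 5 steps (steps 2–6).

Steps most likely to fail:

Step 6 (proposed new method). The ring closure may stall because the ester sits on a delocalized tricarbonyl anion; the enone may be consumed by intramolecular conjugate addition or oligomerization before the arene adds; and long exposure to base may scramble the methylene bridges. The fallback uses known chemistry, keeps the C1–C6 Claisen closure, builds the outer ring before the bridge, sets out from 5 and comes back at 15. The dianion 7, made as in step 2, is acylated at its γ-carbon with N-methoxy-N-methylacetamide to give methyl 4,4-dimethyl-3,5-dioxohexanoate F1. t-BuOK in THF then closes the same ring bond on this simple β-keto ester and gives filicinic acid F2. Friedel–Crafts C-acylation with butyryl chloride 10 and AlCl3 gives butyrylfilicinic acid F3. Condensation of F3 (2 equiv), aqueous formaldehyde and 4 in dilute aqueous KOH at 0 °C, the classical methylene bridging of acylphloroglucinols, should then give 15.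

Step 2. Proton transfer from the enolizable aldehyde to the hindered tertiary carbanion, or retro-aldol cleavage on warming, may take the place of addition. The fallback replaces the strongly basic dianion by a neutral silyl dienolate, sets out from 5 and comes back at 8. TMSCl and Et3N give methyl 4-methyl-3-[(trimethylsilyl)oxy]pent-2-enoate F4. LDA followed by TMSCl gives 1-methoxy-4-methyl-1,3-bis[(trimethylsilyl)oxy]penta-1,3-diene F5. A Mukaiyama aldol addition of F5 to 6 with TiCl4 in CH2Cl2 at −78 °C should then give 8 at the γ-carbon.

Step 5. Oxidation at the tricarbonyl enol carbon or Baeyer–Villiger insertion may compete with the second oxidation at sulfur. The fallback activates the sulfide by alkylation instead of oxidation, sets out from 11 and comes back at 13 in the flask of step 6. Methyl trifluoromethanesulfonate in CH2Cl2 at 0 °C gives [6-butanoyl-7-methoxy-4,4-dimethyl-3,5,7-trioxoheptyl](dimethyl)sulfonium trifluoromethanesulfonate F6. Used in place of 12 under the conditions of step 6, F6 should lose dimethyl sulfide by the same E1cB path and release 13.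

**Further compounds**

F1 | step 6 | methyl 4,4-dimethyl-3,5-dioxohexanoate | COC(=O)CC(=O)C(C)(C)C(C)=O
F2 | step 6 | filicinic acid (3,5-dihydroxy-4,4-dimethylcyclohexa-2,5-dien-1-one) | CC1(C)C(O)=CC(=O)C=C1O
F3 | step 6 | butyrylfilicinic acid (2-butanoyl-3,5-dihydroxy-4,4-dimethylcyclohexa-2,5-dien-1-one) | CCCC(=O)C1=C(O)C(C)(C)C(O)=CC1=O
F4 | step 2 | methyl 4-methyl-3-[(trimethylsilyl)oxy]pent-2-enoate | COC(=O)C=C(O[Si](C)(C)C)C(C)C
F5 | step 2 | 1-methoxy-4-methyl-1,3-bis[(trimethylsilyl)oxy]penta-1,3-diene | COC(O[Si](C)(C)C)=CC(O[Si](C)(C)C)=C(C)C
F6 | step 5 | [6-butanoyl-7-methoxy-4,4-dimethyl-3,5,7-trioxoheptyl](dimethyl)sulfonium trifluoromethanesulfonate | COC(=O)C(C(=O)CCC)C(=O)C(C)(C)C(=O)CC[S+](C)C.[O-]S(=O)(=O)C(F)(F)F
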